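**Plan**

- Retrosynthesis: the three phenolic O–Si bonds are cut first, then the furan C2=C3 bond. C3 is the formyl carbon of a ring A salicylaldehyde and C2 is the carboxyl carbon of a chroman-5-carboxylic acid; both sit at carbonyl oxidation level and O1 already links them as an aryl ester. The ester C–O bond is cut next.
- Ring A fragment: the bond from the ring carbon to the quaternary carbon of the 2-methylbut-3-en-2-yl group comes from a Claisen rearrangement of a prenyl ether on the oxygen para to the formyl group. The para carbon is then blocked and the two ortho carbons are equivalent. A prenyl ether on an oxygen ortho to the formyl group is avoided, because it would be expected to shift on to the free para carbon and give the linear prenyl isomer.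
- Chroman fragment: the aryl–C4 bond comes from a Sonogashira coupling, and the pyran O1–C2 bond from ether cleavage with ring closure onto the tertiary alcohol.
- Forward order: ring A side chain and silyl pattern (steps 1–3), pyran ring (step 6), ester union (step 10), furan ring (step 11), desilylation (step 12).
- Stereochemistry: the target has no stereocentre and no configured double bond, so nothing has to be set.

Key step: step 11

**Route**

Step 1
Reactants: 1 2,4,6-trihydroxybenzaldehyde; 2 3-methylbut-2-en-1-ol
Product: 3 2,6-dihydroxy-4-[(3-methylbut-2-en-1-yl)oxy]benzaldehyde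
Conditions: PPh3, DIAD, THF, 0 °C → rt (1 equiv of 2)
Reagents that add atoms: none
Why: Mitsunobu etherification alkylates the most acidic hydroxyl, here the 4-OH para to the formyl group, because the two ortho hydroxyls are hydrogen-bonded to the carbonyl oxygen and are weaker acids, and the neutral conditions avoid the C-alkylation that phloroglucinol phenoxides show with prenyl halides.

Step 2
Reactants: 3 2,6-dihydroxy-4-[(3-methylbut-2-en-1-yl)oxy]benzaldehyde
Product: 4 2,4,6-trihydroxy-3-(2-methylbut-3-en-2-yl)benzaldehyde
Conditions: EtOH–H2O (4:1), degassed, sealed tube, 130 °C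
Reagents that add atoms: none
Why: The aromatic Claisen rearrangement ([3,3]-sigmatropic shift) of the aryl prenyl ether delivers the 1,1-dimethylallyl group to an ortho carbon, the two ortho carbons being equivalent by symmetry and the para carbon carrying the formyl group so that a following Cope shift finds no free site, while the aqueous medium should let the shift run below the temperature at which a neighbouring hydroxyl adds to the new vinyl group.

Step 3
Reactants: 4 2,4,6-trihydroxy-3-(2-methylbut-3-en-2-yl)benzaldehyde
Product: 5 4,6-bis(tert-butyldimethylsilyloxy)-2-hydroxy-3-(2-methylbut-3-en-2-yl)benzaldehyde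
Conditions: TBSCl (2.2 equiv), imidazole, DMF, 0 °C → rt
Reagents that add atoms: tert-butyldimethylsilyl chloride, CC(C)(C)[Si](C)(C)Cl
Why: Silyl ether formation with a bulky chlorosilane follows steric access, so the 4-OH and the 6-OH should react and the 2-OH should stay free, since it is flanked by the quaternary carbon of the side chain and by the formyl group and is held in a hydrogen bond to the carbonyl oxygen.

Step 4
Reactants: 6 2-bromo-3,5-dimethoxybenzaldehyde; 7 2-methylbut-3-yn-2-ol
Product: 8 2-(3-hydroxy-3-methylbut-1-yn-1-yl)-3,5-dimethoxybenzaldehyde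
Conditions: PdCl2(PPh3)2 (cat.), CuI (cat.), Et3N, DMF, 70 °C
Reagents that add atoms: none
Why: Sonogashira coupling of a terminal alkyne with an aryl bromide whose ortho formyl group speeds oxidative addition is routine for 2-bromobenzaldehydes and for this alkynol.

Step 5
Reactants: 8 2-(3-hydroxy-3-methylbut-1-yn-1-yl)-3,5-dimethoxybenzaldehyde
Product: 9 2-(3-hydroxy-3-methylbutyl)-3,5-dimethoxybenzaldehyde
Conditions: H2 (1 atm), 10% Pd/C, EtOAc, rt, stopped after 2 equiv of H2
Reagents that add atoms: none
Why: Catalytic hydrogenation over palladium on carbon saturates an alkyne much faster than it reduces an electron-rich aryl aldehyde in a non-protic solvent at one atmosphere, so the triple bond should be reduced selectively.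

Step 6
Reactants: 9 2-(3-hydroxy-3-methylbutyl)-3,5-dimethoxybenzaldehyde
Product: 10 7-hydroxy-2,2-dimethylchroman-5-carbaldehyde
Conditions: BBr3, CH2Cl2, −78 °C → rt; aq. NaHCO3
Reagents that add atoms: none
Why: BBr3 ether cleavage removes both methyl groups while the Lewis acid ionises the tertiary alcohol, and the tertiary carbocation (or bromide) is captured by the only oxygen within reach, the one ortho to the chain, in an acid-mediated cycloetherification that closes the 2,2-dimethylchroman ring.

Step 7
Reactants: 10 7-hydroxy-2,2-dimethylchroman-5-carbaldehyde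
Product: 11 7-(tert-butyldimethylsilyloxy)-2,2-dimethylchroman-5-carbaldehyde
Conditions: TBSCl, imidazole, DMF, rt
Reagents that add atoms: tert-butyldimethylsilyl chloride, CC(C)(C)[Si](C)(C)Cl
Why: Silylation of an unhindered phenol with TBSCl and imidazole is a standard protection and leaves the aldehyde untouched.

Step 8
Reactants: 11 7-(tert-butyldimethylsilyloxy)-2,2-dimethylchroman-5-carbaldehyde
Product: 12 7-(tert-butyldimethylsilyloxy)-2,2-dimethylchroman-5-carboxylic acid
Conditions: NaClO2, NaH2PO4, 2-methyl-2-butene, t-BuOH–H2O, rt
Reagents that add atoms: sodium chlorite, [Na+].[O-]Cl=O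
Why: Pinnick oxidation converts the aldehyde to the acid near pH 4, where an aryl silyl ether is stable, and the alkene scavenger removes hypochlorous acid before it can chlorinate the electron-rich ring.

Step 9
Reactants: 12 7-(tert-butyldimethylsilyloxy)-2,2-dimethylchroman-5-carboxylic acid
Product: 13 7-(tert-butyldimethylsilyloxy)-2,2-dimethylchroman-5-carbonyl chloride
Conditions: 1-chloro-N,N,2-trimethylprop-1-en-1-amine, CH2Cl2, 0 °C → rt; evaporation, used crude
Reagents that add atoms: 1-chloro-N,N,2-trimethylprop-1-en-1-amine, CC(C)=C(Cl)N(C)C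
Why: Acid chloride formation with an α-chloroenamine runs under neutral conditions without free HCl, which spares the aryl silyl ether.

Step 10
Reactants: 5 4,6-bis(tert-butyldimethylsilyloxy)-2-hydroxy-3-(2-methylbut-3-en-2-yl)benzaldehyde; 13 7-(tert-butyldimethylsilyloxy)-2,2-dimethylchroman-5-carbonyl chloride
Product: 14 2-formyl-3,5-bis(tert-butyldimethylsilyloxy)-6-(2-methylbut-3-en-2-yl)phenyl 7-(tert-butyldimethylsilyloxy)-2,2-dimethylchroman-5-carboxylate
Conditions: Et3N, DMAP, CH2Cl2, 0 °C → rt
Reagents that add atoms: none
Why: DMAP-catalysed acylation of a phenol by an aroyl chloride (acyl transfer through the N-acylpyridinium ion) tolerates a hydroxyl flanked by a tertiary alkyl group and a formyl group, as in esters of 3-tert-butylsalicylaldehydes, and this is the only free hydroxyl in 5.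

Step 11
Reactants: 14 2-formyl-3,5-bis(tert-butyldimethylsilyloxy)-6-(2-methylbut-3-en-2-yl)phenyl 7-(tert-butyldimethylsilyloxy)-2,2-dimethylchroman-5-carboxylate
Product: 15 4,6-bis(tert-butyldimethylsilyloxy)-2-[7-(tert-butyldimethylsilyloxy)-2,2-dimethylchroman-5-yl]-7-(2-methylbut-3-en-2-yl)-1-benzofuran
Conditions: TiCl3, Zn dust, DME, reflux; 14 added slowly in DME (syringe pump, high dilution); aq. K2CO3 work-up
Reagents that add atoms: none
Why: Low-valent titanium formed from TiCl3 and Zn transfers an electron to the formyl group, and the titanium-bound ketyl carbon (the future C3) adds to the ester carbonyl carbon held beside it through O1 (the future C2); the resulting titanium diolate gives up both oxygens to titanium and leaves the C2=C3 double bond of the aromatic furan. The closest known reaction type is the titanium-mediated intramolecular carbonyl coupling of McMurry type between an aryl ketone or aldehyde and a neighbouring acyloxy group, which turns 2-acyloxyaryl carbonyl compounds into benzofurans. The furan ring closes in a 5-exo-trig mode, the ketyl carbon attacking the ester C=O that lies outside the forming ring. No stereocentre is created. The step needs ring closure to win over pinacol dimerisation and over-reduction of the aldehyde, which the ortho placement of the ester, the two ortho substituents around the formyl group and slow addition at high dilution should secure. The direction of closure is unambiguous because only one of the two oxygens ortho to the formyl group carries an acyl group, the other being a silyl ether, and the silyl ethers and the terminal alkene should not react with low-valent titanium.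

Step 12
Reactants: 15 4,6-bis(tert-butyldimethylsilyloxy)-2-[7-(tert-butyldimethylsilyloxy)-2,2-dimethylchroman-5-yl]-7-(2-methylbut-3-en-2-yl)-1-benzofuran
Product: 16 2-(7-hydroxy-2,2-dimethylchroman-5-yl)-7-(2-methylbut-3-en-2-yl)-1-benzofuran-4,6-diol (CNP0300714.0)
Conditions: Bu4NF, AcOH, THF, 0 °C
Reagents that add atoms: none
Why: Fluoride-mediated desilylation cleaves all three aryl silyl ethers through pentacoordinate silicon, and the acetic acid buffer keeps the medium near neutral, so that the triphenol is not exposed to strong base and the 1,1-dimethylallyl group, which lies next to a free hydroxyl, is not exposed to strong acid.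

**Compound list**

1 | 2,4,6-trihydroxybenzaldehyde | O=Cc1c(O)cc(O)cc1O | starting material
2 | 3-methylbut-2-en-1-ol | CC(C)=CCO | starting material
3 | 2,6-dihydroxy-4-[(3-methylbut-2-en-1-yl)oxy]benzaldehyde | O=Cc1c(O)cc(OCC=C(C)C)cc1O | intermediate
4 | 2,4,6-trihydroxy-3-(2-methylbut-3-en-2-yl)benzaldehyde | C=CC(C)(C)c1c(O)cc(O)c(C=O)c1O | intermediate
5 | 4,6-bis(tert-butyldimethylsilyloxy)-2-hydroxy-3-(2-methylbut-3-en-2-yl)benzaldehyde | C=CC(C)(C)c1c(O)c(C=O)c(O[Si](C)(C)C(C)(C)C)cc1O[Si](C)(C)C(C)(C)C | intermediate
6 | 2-bromo-3,5-dimethoxybenzaldehyde | COc1cc(OC)c(Br)c(C=O)c1 | starting material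
7 | 2-methylbut-3-yn-2-ol | CC(C)(O)C#C | starting material
8 | 2-(3-hydroxy-3-methylbut-1-yn-1-yl)-3,5-dimethoxybenzaldehyde | COc1cc(OC)c(C#CC(C)(C)O)c(C=O)c1 | intermediate
9 | 2-(3-hydroxy-3-methylbutyl)-3,5-dimethoxybenzaldehyde | COc1cc(OC)c(CCC(C)(C)O)c(C=O)c1 | intermediate
10 | 7-hydroxy-2,2-dimethylchroman-5-carbaldehyde | O=Cc1cc(O)cc2c1CCC(C)(C)O2 | intermediate
11 | 7-(tert-butyldimethylsilyloxy)-2,2-dimethylchroman-5-carbaldehyde | O=Cc1cc(O[Si](C)(C)C(C)(C)C)cc2c1CCC(C)(C)O2 | intermediate
12 | 7-(tert-butyldimethylsilyloxy)-2,2-dimethylchroman-5-carboxylic acid | O=C(O)c1cc(O[Si](C)(C)C(C)(C)C)cc2c1CCC(C)(C)O2 | intermediate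
13 | 7-(tert-butyldimethylsilyloxy)-2,2-dimethylchroman-5-carbonyl chloride | O=C(Cl)c1cc(O[Si](C)(C)C(C)(C)C)cc2c1CCC(C)(C)O2 | intermediate
14 | 2-formyl-3,5-bis(tert-butyldimethylsilyloxy)-6-(2-methylbut-3-en-2-yl)phenyl 7-(tert-butyldimethylsilyloxy)-2,2-dimethylchroman-5-carboxylate | O=Cc1c(O[Si](C)(C)C(C)(C)C)cc(O[Si](C)(C)C(C)(C)C)c(C(C)(C)C=C)c1OC(=O)c1cc(O[Si](C)(C)C(C)(C)C)cc2c1CCC(C)(C)O2 | intermediate
15 | 4,6-bis(tert-butyldimethylsilyloxy)-2-[7-(tert-butyldimethylsilyloxy)-2,2-dimethylchroman-5-yl]-7-(2-methylbut-3-en-2-yl)-1-benzofuran | C=CC(C)(C)c1c(O[Si](C)(C)C(C)(C)C)cc(O[Si](C)(C)C(C)(C)C)c2cc(-c3cc(O[Si](C)(C)C(C)(C)C)cc4c3CCC(C)(C)O4)oc12 | intermediate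
16 | 2-(7-hydroxy-2,2-dimethylchroman-5-yl)-7-(2-methylbut-3-en-2-yl)-1-benzofuran-4,6-diol | C=CC(C)(C)c1c(O)cc(O)c2cc(-c3cc(O)cc4c3CCC(C)(C)O4)oc12 | target

**Step count**

Total: 12 steps. Longest linear sequence: 9 steps (steps 4, 5, 6, 7, 8, 9, 10, 11, 12, from 6 to 16).

**Steps most likely to fail**

Step 11 (key step). Intermolecular pinacol coupling or plain reduction of the hindered aldehyde, or reductive cleavage of the aryl ester, may outrun ring closure, and the Lewis-acidic titanium and zinc chlorides may strip a silyl ether at reflux. The fallback is the intramolecular Wittig benzofuran synthesis, which forms the same C2=C3 bond from the same two carbons but makes the benzylic carbon the nucleophile. It sets out from 5 and uses 13. NaBH4 in THF–MeOH at 0 °C should reduce the formyl group of 5 to 3,5-bis(tert-butyldimethylsilyloxy)-2-(hydroxymethyl)-6-(2-methylbut-3-en-2-yl)phenol F1. PPh3·HBr in MeCN at 60 °C should convert this salicyl alcohol, through its ortho-quinone methide, into {[4,6-bis(tert-butyldimethylsilyloxy)-2-hydroxy-3-(2-methylbut-3-en-2-yl)phenyl]methyl}triphenylphosphonium bromide F2. Heating F2 with 13 and Et3N in toluene should acylate the phenol, form the ylide and close the furan by Wittig olefination of the ester carbonyl, which comes back to the route at 15.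

Step 2. At the temperature of the rearrangement a free hydroxyl next to the new side chain may add to its vinyl group (ring closure to a 2,3,3-trimethyl-2,3-dihydrobenzofuran), or the hot protic medium may ionise the prenyl ether and lead to loss or migration of the prenyl group. The fallback rearranges a fully protected ether in an aprotic medium and sets out from 3. TBSCl (excess) and imidazole in DMF at 40 °C should give 2,6-bis(tert-butyldimethylsilyloxy)-4-[(3-methylbut-2-en-1-yl)oxy]benzaldehyde F3. Heating F3 in N,N-diethylaniline at 180 °C should bring about the same Claisen rearrangement and give 2,6-bis(tert-butyldimethylsilyloxy)-4-hydroxy-3-(2-methylbut-3-en-2-yl)benzaldehyde F4, whose only free hydroxyl is the weakly nucleophilic one para to the formyl group. Bu4NF with AcOH in THF at 0 °C then removes both silyl groups and comes back to the route at 4.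

Step 3. The second silyl group may go to the hindered, hydrogen-bonded 2-OH instead of the 6-OH, or silylation of the 4-OH beside the quaternary carbon may stall, so that regioisomeric bis-silyl ethers form. The fallback silylates one ortho oxygen while the two are still equivalent and lets the rearrangement set the regiochemistry; it sets out from 3. TBSCl (1 equiv) and imidazole in CH2Cl2 at 0 °C should give 2-(tert-butyldimethylsilyloxy)-6-hydroxy-4-[(3-methylbut-2-en-1-yl)oxy]benzaldehyde F5. Claisen rearrangement in N,N-diethylaniline at 170 °C should go to the carbon beside the hydrogen-bonded hydroxyl and not to the one beside the bulky silyl ether (chelation-induced bond fixation, as known for 4-allyloxy-2-hydroxyaryl carbonyl compounds), giving 6-(tert-butyldimethylsilyloxy)-2,4-dihydroxy-3-(2-methylbut-3-en-2-yl)benzaldehyde F6. TBSCl (1 equiv) and imidazole in DMF at 0 °C should then silylate the non-chelated 4-OH and come back to the route at 5.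

**Further compounds**

F1 | step 11 | 3,5-bis(tert-butyldimethylsilyloxy)-2-(hydroxymethyl)-6-(2-methylbut-3-en-2-yl)phenol | OCc1c(O[Si](C)(C)C(C)(C)C)cc(O[Si](C)(C)C(C)(C)C)c(C(C)(C)C=C)c1O
F2 | step 11 | {[4,6-bis(tert-butyldimethylsilyloxy)-2-hydroxy-3-(2-methylbut-3-en-2-yl)phenyl]methyl}triphenylphosphonium bromide | [Br-].C=CC(C)(C)c1c(O)c(C[P+](c2ccccc2)(c2ccccc2)c2ccccc2)c(O[Si](C)(C)C(C)(C)C)cc1O[Si](C)(C)C(C)(C)C
F3 | step 2 | 2,6-bis(tert-butyldimethylsilyloxy)-4-[(3-methylbut-2-en-1-yl)oxy]benzaldehyde | O=Cc1c(O[Si](C)(C)C(C)(C)C)cc(OCC=C(C)C)cc1O[Si](C)(C)C(C)(C)C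
F4 | step 2 | 2,6-bis(tert-butyldimethylsilyloxy)-4-hydroxy-3-(2-methylbut-3-en-2-yl)benzaldehyde | C=CC(C)(C)c1c(O)cc(O[Si](C)(C)C(C)(C)C)c(C=O)c1O[Si](C)(C)C(C)(C)C
F5 | step 3 | 2-(tert-butyldimethylsilyloxy)-6-hydroxy-4-[(3-methylbut-2-en-1-yl)oxy]benzaldehyde | O=Cc1c(O)cc(OCC=C(C)C)cc1O[Si](C)(C)C(C)(C)C
F6 | step 3 | 6-(tert-butyldimethylsilyloxy)-2,4-dihydroxy-3-(2-methylbut-3-en-2-yl)benzaldehyde | C=CC(C)(C)c1c(O)cc(O[Si](C)(C)C(C)(C)C)c(C=O)c1O
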